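The readings come from a simulation from invented constants; noise was put on by code.

The pitfall in repeating this run is to expect more free base to buy more turnover, when no earlier run has moved that charge.

| flask | electrophile | free base | gas | remark | time |
|---|---|---|---|---|---|
| larch | 0.074 M | 2 equiv | 4 mM (held) | run made earlier |  |
| west | 0.11 M | 3.00 equiv | 4.0 mM (held) |  | 20 h |
| south | 0.11 M | 2.00 equiv | 4.0 mM (held) |  | 20 h |

larch run (percent of the electrophile charged)

| time / h | electrophile / % | target / % |
|---|---|---|
| 0.667 | 97.3 | 1.6 |
| 2.00 | 89.1 | 6.5 |
| 3.00 | 84.2 | 9.2 |
| 5.00 | 75.8 | 15.7 |
| 8.00 | 64.1 | 23.6 |

(readings scatter by 0.5 percentage points)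

- at the start none of the gas is in solution
- no earlier run changes the charge of free base; that part of a forecast is a guess

- part of the electrophile that has reacted at the end, west
- part of the electrophile that has reacted at the end, south
- what raising the equivalents of free base from its lowest to its highest value here does to the part of the electrophile that has reacted (changes below 5 percentage points count as none) (it rises / it falls / no change)

I take the end state to be electrophile used up, in west at 3.00 equiv of free base and in south at 2.00 equiv, so the question is how far along that road each flask stands at 20 h. To measure the pace I read the larch table row by row as a pseudo-first-order loss constant, minus the logarithm of the fraction of electrophile left, divided by the time 0.0556 h⁻¹, taken from the last row, and as an estimate I let c(electrophile) fall as exp(−k·t) while the gas is held. No gas is in solution at the start, and the first row gives 0.0410 h⁻¹, less than k, on a loss of 2.7 percentage points that carries the scatter. The second row gives 0.0577 h⁻¹, which is close to the last row, so the reading is steady. I carry k unchanged from 0.074 M to 0.11 M, and, as a guess, unchanged by free base, which gives 67.1% for both west and south, hence no change.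

The forecast parts from me here: it gives 86% for west and 73% for south, and its answer on free base is "it rises", on this ground: “I assume the rate goes as gas × base × electrophile, with base consumed”.

The flask gives 68.0% in west and 68.0% in south, against my 67.1% for both, so the answer on free base is "no change".

    nucleophile + acid set free ⇌ protonated nucleophile, settled at all times (K = 3.20 × 10⁵ M⁻¹)
    acid set free + free base ⇌ salt of the base (K = 2.90 × 10⁵ M⁻¹, k = 4.60 × 10⁻⁴ M⁻¹ s⁻¹)
    electrophile + nucleophile → acid set free + target (k = 0.00300 M⁻¹ s⁻¹)
    gas ⇌ nucleophile, rate k4*(csat - [nucleophile]) (kL = 0.00220 s⁻¹)
    2 electrophile → homo dimer (k = 4.40 × 10⁻⁵ M⁻¹ s⁻¹)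

South at 20.0 h still holds 99.9% of its free base, protonated nucleophile stands at 0.0458 M against 1.73 × 10⁻⁴ M of salt of the base, and the path from acid set free and free base to that salt makes no difference to the turnover. The same flask as south read at 30 h is the neighbour: exp(−k·t) with the larch constant gives 81.1% reacted, and the flask gives 80.4%, with 20% of the electrophile left, 28.4% as homo dimer and 52.0% as target.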